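A one-step world has substrate meeting reagent and a yield read off a single rate constant; these flasks also have a road to homo dimer, so the thing to watch is the toll on that road.

the same everywhere: substrate 0.45 M; reagent 1.05 equiv; time 15 s

| flask | temperature |
|---|---|
| autumn | 90 °C |
| spring | 65 °C |
| dawn | 40 °C |

    reagent + reactive form → product (k1 = 0.13 L mol⁻¹ s⁻¹, Ea1 = 44.0 kJ mol⁻¹)
    substrate ⇌ reactive form (K2 = 1.0, k2 = 3.2 s⁻¹, Ea2 = 65.0 kJ mol⁻¹, ΔH2 = −28.0 kJ mol⁻¹)
    crystals ⇌ product, rate k3*(cs3 - [product]) while solid is left; crystals form when [product] > cs3 (cs3 = 0.15 M, k3 = 0.64 s⁻¹)
    2 substrate → homo dimer (k4 = 0.0096 L mol⁻¹ s⁻¹, Ea4 = 71.0 kJ mol⁻¹)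
    (constants at 40 °C)

- a species is counted by the substrate in it: one homo dimer counts as two
- amounts and yields of product count crystals too
- a doubled species enters its step squared and goes two at a time
- given per volume of solution although it is solid: crystals
- all constants are for 40 °C and move with temperature by the activation energies and enthalpies

* which flask leads in amount of product, in percent of the substrate charged ("all alike" within 1.5 percentage points) (autumn / spring / dawn / all alike)
* how much product is there at the end, in percent of the substrate charged: autumn
* how much product is there at the end, in percent of the substrate charged: spring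
* how much product is there at the end, in percent of the substrate charged: dawn

- At dawn the equilibrium constant of the reactive form is paired with a forward constant of 3.2 s⁻¹, against 0.0614 s⁻¹ for the drain of reactive form by reagent. In autumn the forward step alone starts at 270 times the loss to homo dimer. So I hold [reactive form] = K[substrate], with K at 0.227 in autumn, 0.452 in spring and 1.00 at dawn.
- I count [substrate] + [reactive form] as one pool. Its coupling constant is a = (coupling constant)·K/(1+K), which gives 0.247 L mol⁻¹ s⁻¹ in autumn, 0.141 L mol⁻¹ s⁻¹ in spring and 0.0650 L mol⁻¹ s⁻¹ at dawn.
- The toll c (the selectivity factor) is the substrate lost to homo dimer per substrate coupled, at equal pool and [reagent]: c = 2·(dimer constant)/[(coupling constant)·K·(1+K)]. It is 2.21 in autumn, 0.485 in spring and 0.0738 at dawn.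
- With [reagent] held steady at a value G and S the substrate charge, the yield is Y = (G/(c·S))·ln[1 + (c·S/G)(1 − e^(−a·G·t))]. As c shrinks, this returns the one-step world. Crystals count as product and stand left of no coupling arrow, so I leave them out of the sum.
- The first pass puts G at the charge, 0.473 M, and gives 47.9 % for autumn, 55.5 % for spring and 36.4 % for dawn.
- The weak link is that steady reagent: each turn of coupling consumes one reagent. I reforge it by setting G to the charge less 0.5 of the first-pass product: 0.365 M, 0.348 M and 0.391 M.
- I commit to 40.6 % for autumn, 45.1 % for spring and 31.2 % for dawn, so spring leads.
- The forecast names spring, with 41 % for autumn, 44.7 % for spring and 30.8 % for dawn, on the ground that “spring sits near the sweet spot, autumn loses substrate to dimer”. Its autumn stands 0.40 percentage points above mine and its dawn 0.40 points below mine.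
- The simulation gives spring in the lead, with 41.1 % for autumn, 45.4 % for spring and 31.1 % for dawn. Spring's lead over autumn is 4.3 points, against a margin of 1.5 points.
- The neighbouring flask is autumn read at 25 s, with the toll still 2.21. The first pass gives 52.1 %, which sets G at 0.355 M, and the second pass gives 44.7 %. The simulation of that autumn flask gives 45.5 % of product, with 3.36 % of the substrate still there.

(The constants used here were set for the occasion, and the outcome is calculated.)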